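Remark on the chemistry (assumption): germacrane numbering is used throughout, with C1 and C10 the oxirane carbons, C14 the formyl carbon on C10, C4=C5 the alkene, C15 the methyl on C4, C6 and C8 the acetoxy carbons, C7 the carbon bearing the isopropyl group and C11–C13 the isopropyl carbons; the SMILES is read as (1R,6R,7S,8R,10S), 4E, with C2 and C9 cis on the oxirane.

## Structural features

The only carbocycle is the ten-membered germacrane ring C1–C10, and an oxirane is fused to it at C1–C10. C4=C5 is an E-trisubstituted alkene inside the ring (C3 and C6 trans), which strains the ring and makes direct closure hard. On the oxirane the ring carbons C2 and C9 are cis, so its parent alkene is "ring-cis", and the quaternary C10 carries the formyl carbon C14. C6(OAc), C7(iPr) and C8(OAc) are three contiguous stereocentres; along a zigzag C5–C9 they are 6,7-anti, 7,8-syn and 6,8-anti, and C6 is also allylic to C4=C5. The fragile groups are the α,β-epoxy aldehyde (base, nucleophiles, Lewis acids), the allylic acetate at C6 and, at the diene stage, the 1(10),4-diene (acid-induced transannular cyclisation, thermal Cope rearrangement). The real difficulty is twofold: closing the ring with the E-alkene in place while fixing the C6–C7–C8 triad, and reaching a ring-cis C1/C10 unit with an oxidised C14. The key step exploits the pair C6/C7, a secondary allylic carbinol carbon next to a ring carbon that bears the three-carbon branch C11–C13. This pair is the retron of a [2,3]-Wittig rearrangement in which an oxygen bridge from C6 to C12, absent from the target, is broken.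

## Logic of the disconnections

19 to 18 to 17. The C1–O and C10–O bonds of the oxirane are cut and C14 is lowered to the alcohol level. The epoxy aldehyde is the most fragile group and should come last, and the C14 hydroxyl of 17 lets a reagent pick one alkene and one face. Two stereocentres and the aldehyde disappear. The demand is that 17 already has C2 and C9 cis, that C4=C5 stays untouched and that oxygen reaches the face that gives 1R.

17 to 16 to 15. The C14–O bond is cut. C10 then carries a plain methyl group, and the ring is a regular (E,E)-1(10),4-diene whose carbon chain can be bought as an open C15 chain. Neither the C14 oxygen nor the ring-cis geometry has to be carried through the ring closure. The allylic oxidation must choose C14 over C9, C2, C3 and C15, and through 16 it must turn C1=C10 from ring-trans to ring-cis.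

15 to 14 to 13 to 12. The two acetyl–oxygen bonds are cut, the C11=C12 unsaturation is restored and O8 is reattached to its aminoxyl carrier. This uncovers the carbinol/isopropenyl pair at C6/C7. Only functional group changes lie between 12 and 15. The demand is that the 1,1-disubstituted alkene is saturated in the presence of two ring alkenes.

12 to 11 to 10 (key). The C6–C7 ring bond is cut and O6 is reconnected to C12. The strained ten-membered carbocycle becomes an unstrained thirteen-membered bis-allylic ether with one stereocentre (C8). The ring closure, C6, C7, the free C6 hydroxyl and the C11–C13 branch all come from one isomerisation. The demands are carbanion formation at C6 and not at C12, [2,3] rather than [1,2] migration, and relay of C8 to C7 and C6. In one sentence: a thirteen-membered cyclic bis-allylic ether contracts to the ten-membered carbocycle by a transannular [2,3]-Wittig rearrangement.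

10 to 9 to 8. One C–O bond of the ether is cut. Both termini of 8 are primary allylic alcohols, and activating either one leads to the same ether. No protecting groups are needed to tell the ends apart. The demand is single activation and intramolecular closure under dilution.

8 to 7 to 5 + 6. The C7=C11 double bond is cut. The Z geometry (C8 cis to C12) decides the C6/C7 relation in the key step, and a Z-selective olefination of an α-oxy aldehyde supplies it. C11–C13 come from 6, which is bought. The demand is Z selectivity without epimerisation at C8.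

5 to 4. The C8–O bond is cut. C8 is the α-carbon of an aldehyde, so one catalytic step sets the only stereocentre that is not relayed. The group introduced is also the base-stable, very bulky protecting group for O8. Compound 4 is achiral. The demand is enantiofacial control on the enamine of 4.

4 to 3 to 2 to 1. C7 is reconnected to the C3 terminus that is lost on cleavage. Compound 1 holds C1–C10, C14, C15 and both E alkenes, so twelve of the fifteen skeletal carbons and two alkene geometries are bought. The demand is site-selective functionalisation of the terminal alkene of 1.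

## Other disconnections considered

Alternative 1: (the first that comes to mind) The cut is C5–C6, and the forward key step is a Ni/Cr-mediated (Nozaki–Hiyama–Kishi) closure of the open-chain vinyl iodide aldehyde A1 to the cyclic allylic alcohol A2. The strained (E,E)-cyclodecadiene would have to be closed directly from an open chain, so ring strain and entropy are paid in the same step. C6 would be set by addition to an α-branched, β-silyloxy aldehyde, where 1,2- and 1,3-induction do not reinforce each other for the required 6,7-anti/6,8-anti pattern. C7 and C8 would need a separate auxiliary-based aldol, and both trisubstituted alkenes would have to be built. The chosen plan buys both alkenes and sets C6 and C7 in the ring-forming event.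

Alternative 2: The cut is C2–C3 with reconnection of C5 to C10, and the forward key step is an anionic oxy-Cope ring expansion of the cis-1-vinyl-2-isopropenylcyclohexanol A3 to the cyclodecenone A4. The rearrangement type is reliable, but A3 is a pentasubstituted cyclohexane. Its C6 oxygen must be cis to the C7 isopropyl group, whereas external reagents add to such rings anti to that group. The C10 carbinol needs the less accessible face of the ketone. C14 is absent and has to be added to the C10 ketone afterwards. The simplification is small, and the precursor costs more steps than the whole chosen route up to its key step.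

Alternative 3: The cut is C1=C10, and the forward key step is an intramolecular Horner–Wadsworth–Emmons closure of the phosphonate aldehyde A5 to the ring enoate A6. The usual E selectivity would give the ring-cis geometry and the C14 carbon directly. However, the step sets no stereocentre, so the full C6–C7–C8 triad and the E-alkene must first be assembled in a linear sequence. Closure of a ten-membered ring that contains an E-alkene from a stabilised carbanion competes with dimerisation. The ester must still be taken to the aldehyde.

Key step: step 7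

## Steps

Step 1
Reactants: 1 (2E,6E)-farnesyl acetate
Product: 3 (2E,6E)-10,11-epoxy-3,7,11-trimethyldodeca-2,6-dien-1-yl acetate (racemic at the epoxide CH), via the 10,11-bromohydrin 2 (not isolated)
Conditions: NBS, THF/H2O, 0 °C; crude 2, then DBU, CH2Cl2, rt
Reagents that add atoms: water, O
Why: Bromohydrin formation in aqueous medium should take the exposed terminal trisubstituted alkene, since the alkene next to the allylic acetate is deactivated; DBU then closes the oxirane by internal SN2 without cleaving the acetate; the new stereocentre is racemic and is destroyed in step 2.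

Step 2
Reactants: 3 (2E,6E)-10,11-epoxy-3,7,11-trimethyldodeca-2,6-dien-1-yl acetate
Product: 4 (2E,6E)-3,7-dimethyl-10-oxodeca-2,6-dien-1-yl acetate
Conditions: H5IO6, THF/Et2O, 0 °C
Reagents that add atoms: none
Why: Periodic acid opens the epoxide to the glycol and cleaves it in the same pot (Malaprade-type glycol cleavage); the two E alkenes and the acetate are inert to it.

Step 3
Reactants: 4 (2E,6E)-3,7-dimethyl-10-oxodeca-2,6-dien-1-yl acetate
Product: 5 (2E,6E,9R)-3,7-dimethyl-10-oxo-9-[(2,2,6,6-tetramethylpiperidin-1-yl)oxy]deca-2,6-dien-1-yl acetate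
Conditions: TEMPO (1.2 equiv), (5R)-5-benzyl-2,2,3-trimethylimidazolidin-4-one·TFA (20 mol %), CuCl2·2H2O (10 mol %), air, acetone, 0 °C
Reagents that add atoms: TEMPO, CC1(C)CCCC(C)(C)N1[O]
Why: This is the organocatalytic enantioselective α-oxyamination of an aldehyde (enamine catalysis joined to Cu(II)/TEMPO); the E-enamine turns away from the gem-dimethyl group, the benzyl group of the (5R) catalyst covers one face, and C–O bond formation on the open face should give C8 as R; the O-piperidinyl group is both the C8 oxygen and its base-stable, bulky protecting group.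

Step 4
Reactants: 5 (2E,6E,9R)-3,7-dimethyl-10-oxo-9-[(2,2,6,6-tetramethylpiperidin-1-yl)oxy]deca-2,6-dien-1-yl acetate; 6 ethyl 2-[bis(2,2,2-trifluoroethoxy)phosphoryl]propanoate
Product: 7 ethyl (2Z,4R,6E,10E)-12-acetoxy-2,6,10-trimethyl-4-[(2,2,6,6-tetramethylpiperidin-1-yl)oxy]dodeca-2,6,10-trienoate
Conditions: 6, KHMDS, 18-crown-6, THF, −78 °C; then 5
Reagents that add atoms: none
Why: The Still–Gennari variant of the Horner–Wadsworth–Emmons reaction gives Z-2-methyl enoates under kinetic control, and α-branched α-oxy aldehydes are good substrates for it; at −78 °C with the preformed anion, neither the acetate nor the C8 centre should be touched.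

Step 5
Reactants: 7 ethyl (2Z,4R,6E,10E)-12-acetoxy-2,6,10-trimethyl-4-[(2,2,6,6-tetramethylpiperidin-1-yl)oxy]dodeca-2,6,10-trienoate
Product: 8 (2Z,4R,6E,10E)-2,6,10-trimethyl-4-[(2,2,6,6-tetramethylpiperidin-1-yl)oxy]dodeca-2,6,10-triene-1,12-diol
Conditions: DIBAL-H (5 equiv), CH2Cl2, −78 to 0 °C; Rochelle salt work-up
Reagents that add atoms: none
Why: DIBAL-H reduces the enoate by 1,2-addition and removes the acetate in the same operation; the alkoxyamine and the alkene geometries are inert to hydride.

Step 6
Reactants: 8 (2Z,4R,6E,10E)-2,6,10-trimethyl-4-[(2,2,6,6-tetramethylpiperidin-1-yl)oxy]dodeca-2,6,10-triene-1,12-diol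
Product: 10 (3E,7E,10R,11Z)-4,8,12-trimethyl-10-[(2,2,6,6-tetramethylpiperidin-1-yl)oxy]-1-oxacyclotrideca-3,7,11-triene, via the 12-O-tosylate 9 (not isolated)
Conditions: NaH (2.5 equiv), THF, 0.002 M, 0 to 40 °C; 1-tosylimidazole (1.0 equiv) by syringe pump
Reagents that add atoms: none
Why: This is a one-pot monosulfonylation and intramolecular Williamson etherification of a diol; sulfonylation at either primary allylic terminus leads to the same ether, so the ends need not be differentiated, and slow addition to the bis-alkoxide under dilution favours closure of the unstrained thirteen-membered ring over a second sulfonylation.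

Step 7
Reactants: 10 (3E,7E,10R,11Z)-4,8,12-trimethyl-10-[(2,2,6,6-tetramethylpiperidin-1-yl)oxy]-1-oxacyclotrideca-3,7,11-triene
Product: 12 (1R,2E,6E,9R,10R)-3,7-dimethyl-10-(prop-1-en-2-yl)-9-[(2,2,6,6-tetramethylpiperidin-1-yl)oxy]cyclodeca-2,6-dien-1-ol, via the C6-lithio ether 11 (not isolated)
Conditions: n-BuLi (1.5 equiv), THF, −78 to −25 °C; then H2O
Reagents that add atoms: none
Why: n-BuLi, precomplexed to the ring oxygen, should remove an α-oxy allylic proton at C6, which is flanked only by the C5 methine, whereas C12–H2 lies between the C13 methyl and, across the Z alkene, the C8 centre with its very large piperidinyloxy group. The carbanion 11 then undergoes a concerted, suprafacial six-electron [2,3]-sigmatropic shift through a five-membered envelope (C6, O, C12, C11, C7) in which C6–C7 forms, O–C12 breaks and C11=C12 appears, and the change from carbanion to alkoxide makes it irreversible. The closest known reaction type is the transannular [2,3]-Wittig ring contraction of thirteen-membered bis-allylic ethers to isopropenyl-substituted cyclodecadienols. The ten-membered ring is closed transannularly (13 to 10) inside a ring that is already formed and unstrained, so the entropy of closure has been paid earlier and the two E alkenes are carried through unchanged. C7 is controlled by C8: A1,3 strain in the Z alkene holds C8–H in the alkene plane towards C12, the short linker from C9 to C5 with its two E alkenes can reach C7 only from the face on which C9 stands, and the C8–O bond is then anti to the forming bond, which is also the stereoelectronically best arrangement and gives 7,8-syn. C6 is controlled by the envelope: the C5 alkenyl substituent takes the exo position away from the C13 methyl on C11, which for a Z allyl unit gives the syn-type product, that is 6,7-anti along the ring backbone, and this places C5 and C8 on the same side as their bridge requires. The step needs lithiation at C6, [2,3] over [1,2] migration (secured by low temperature) and no 1,4-elimination of the C8 oxygen substituent, which can only follow lithiation at the shielded C12.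

Step 8
Reactants: 12 (1R,2E,6E,9R,10R)-3,7-dimethyl-10-(prop-1-en-2-yl)-9-[(2,2,6,6-tetramethylpiperidin-1-yl)oxy]cyclodeca-2,6-dien-1-ol
Product: 13 (1R,2E,6E,9R,10S)-3,7-dimethyl-10-(prop-1-en-2-yl)cyclodeca-2,6-diene-1,9-diol
Conditions: Zn dust, AcOH/THF/H2O, 40 °C
Reagents that add atoms: none
Why: This is a reductive N–O cleavage of an O-alkyl hydroxylamine by zinc in acetic acid; no C–O bond at a stereocentre is broken, so C8 is retained, and the change of the C7 descriptor is only a change of CIP priorities.

Step 9
Reactants: 13 (1R,2E,6E,9R,10S)-3,7-dimethyl-10-(prop-1-en-2-yl)cyclodeca-2,6-diene-1,9-diol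
Product: 14 (6R,7S,8R)-germacra-1(10)E,4E,11-triene-6,8-diyl diacetate
Conditions: Ac2O, pyridine, DMAP (cat.), CH2Cl2, 0 °C to rt
Reagents that add atoms: acetic anhydride, CC(=O)OC(C)=O
Why: This is a DMAP-catalysed acylation of both secondary alcohols under non-acidic conditions that do not endanger the diene; the stereocentres are not involved.

Step 10
Reactants: 14 (6R,7S,8R)-germacra-1(10)E,4E,11-triene-6,8-diyl diacetate
Product: 15 (6R,7S,8R)-germacra-1(10)E,4E-diene-6,8-diyl diacetate
Conditions: H2 (1 atm), RhCl(PPh3)3 (10 mol %), benzene/EtOH, rt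
Reagents that add atoms: none
Why: Homogeneous hydrogenation with Wilkinson's catalyst discriminates by substitution, so the 1,1-disubstituted C11=C12 alkene should be reduced while the two trisubstituted ring alkenes remain; no stereocentre is created.

Step 11
Reactants: 15 (6R,7S,8R)-germacra-1(10)E,4E-diene-6,8-diyl diacetate
Product: 17 (6R,7S,8R)-14-hydroxygermacra-1(10),4E-diene-6,8-diyl diacetate (C2/C9 cis), via the C1 allylic seleninic acid 16 (not isolated)
Conditions: SeO2 (0.3 equiv), t-BuOOH (3 equiv), CH2Cl2, 0 °C to rt
Reagents that add atoms: tert-butyl hydroperoxide, CC(C)(C)OO; selenium dioxide (catalytic oxygen carrier), O=[Se]=O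
Why: In this Riley allylic oxidation the ene step should take the electron-richer C1=C10 alkene (C4=C5 is deactivated by the C6 acetate) and a freely rotating C14–H rather than the ring-bound C9–H next to the C8 acetate, which puts selenium on C1 and leaves a C10=C14 methylene group in 16. The following [2,3] shift of 16 carries oxygen to C14 and rebuilds C1=C10 with C2 trans to the new CH2OH, which is the ring-cis geometry, as this reaction type does on ring-trans 1(10)-germacrenes.

Step 12
Reactants: 17 (6R,7S,8R)-14-hydroxygermacra-1(10),4E-diene-6,8-diyl diacetate (C2/C9 cis)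
Product: 18 (1R,6R,7S,8R,10R)-1,10-epoxy-14-hydroxygermacr-4E-ene-6,8-diyl diacetate
Conditions: Ti(OiPr)4 (15 mol %), D-(−)-DIPT (18 mol %), t-BuOOH, 4 Å MS, CH2Cl2, −20 °C
Reagents that add atoms: tert-butyl hydroperoxide, CC(C)(C)OO
Why: The Sharpless asymmetric epoxidation acts only on the alkene of the free allylic alcohol and is stereospecific, so C2 and C9 stay cis. D-(−)-tartrate is the enantiomer that takes 2- and (3E)-substituted prop-2-en-1-ols to their (2R)-epoxy alcohols, so it should deliver oxygen to the face that gives 10R and, by syn addition, 1R.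

Step 13
Reactants: 18 (1R,6R,7S,8R,10R)-1,10-epoxy-14-hydroxygermacr-4E-ene-6,8-diyl diacetate
Product: 19 (1R,6R,7S,8R,10S)-1,10-epoxy-14-oxogermacr-4E-ene-6,8-diyl diacetate
Conditions: Dess–Martin periodinane, pyridine, CH2Cl2, 0 °C to rt
Reagents that add atoms: none
Why: The Dess–Martin oxidation of a 2,3-epoxy alcohol under buffered, non-nucleophilic conditions leaves the oxirane, the acetates and the alkene untouched; the C10 descriptor changes from R to S only because CHO outranks C1.

## Compound list

1 | (2E,6E)-farnesyl acetate | CC(=O)OC/C=C(\C)CC/C=C(\C)CCC=C(C)C | starting material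
2 | (2E,6E)-10-bromo-11-hydroxy-3,7,11-trimethyldodeca-2,6-dien-1-yl acetate (10,11-bromohydrin, racemic) | CC(=O)OC/C=C(\C)CC/C=C(\C)CCC(Br)C(C)(C)O | intermediate
3 | (2E,6E)-10,11-epoxy-3,7,11-trimethyldodeca-2,6-dien-1-yl acetate (racemic) | CC(=O)OC/C=C(\C)CC/C=C(\C)CCC1OC1(C)C | intermediate
4 | (2E,6E)-3,7-dimethyl-10-oxodeca-2,6-dien-1-yl acetate | CC(=O)OC/C=C(\C)CC/C=C(\C)CCC=O | intermediate
5 | (2E,6E,9R)-3,7-dimethyl-10-oxo-9-[(2,2,6,6-tetramethylpiperidin-1-yl)oxy]deca-2,6-dien-1-yl acetate | CC(=O)OC/C=C(\C)CC/C=C(\C)C[C@@H](ON1C(C)(C)CCCC1(C)C)C=O | intermediate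
6 | ethyl 2-[bis(2,2,2-trifluoroethoxy)phosphoryl]propanoate | CCOC(=O)C(C)P(=O)(OCC(F)(F)F)OCC(F)(F)F | starting material
7 | ethyl (2Z,4R,6E,10E)-12-acetoxy-2,6,10-trimethyl-4-[(2,2,6,6-tetramethylpiperidin-1-yl)oxy]dodeca-2,6,10-trienoate | CC(=O)OC/C=C(\C)CC/C=C(\C)C[C@@H](ON1C(C)(C)CCCC1(C)C)/C=C(/C)C(=O)OCC | intermediate
8 | (2Z,4R,6E,10E)-2,6,10-trimethyl-4-[(2,2,6,6-tetramethylpiperidin-1-yl)oxy]dodeca-2,6,10-triene-1,12-diol | OC/C=C(\C)CC/C=C(\C)C[C@@H](ON1C(C)(C)CCCC1(C)C)/C=C(/C)CO | intermediate
9 | 12-O-(4-methylbenzenesulfonate) of 8 (12-O-tosylate; sulfonate on C6 in germacrane numbering) | Cc1ccc(cc1)S(=O)(=O)OC/C=C(\C)CC/C=C(\C)C[C@@H](ON1C(C)(C)CCCC1(C)C)/C=C(/C)CO | intermediate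
10 | (3E,7E,10R,11Z)-4,8,12-trimethyl-10-[(2,2,6,6-tetramethylpiperidin-1-yl)oxy]-1-oxacyclotrideca-3,7,11-triene | O1C/C=C(\C)CC/C=C(\C)C[C@@H](ON2C(C)(C)CCCC2(C)C)/C=C(/C)C1 | intermediate
11 | 2-lithio derivative of 10 (C6-lithio ether) | O1C([Li])/C=C(\C)CC/C=C(\C)C[C@@H](ON2C(C)(C)CCCC2(C)C)/C=C(/C)C1 | intermediate
12 | (1R,2E,6E,9R,10R)-3,7-dimethyl-10-(prop-1-en-2-yl)-9-[(2,2,6,6-tetramethylpiperidin-1-yl)oxy]cyclodeca-2,6-dien-1-ol | O[C@@H]1/C=C(\C)CC/C=C(\C)C[C@@H](ON2C(C)(C)CCCC2(C)C)[C@@H]1C(C)=C | intermediate
13 | (1R,2E,6E,9R,10S)-3,7-dimethyl-10-(prop-1-en-2-yl)cyclodeca-2,6-diene-1,9-diol | O[C@@H]1/C=C(\C)CC/C=C(\C)C[C@@H](O)[C@@H]1C(C)=C | intermediate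
14 | (6R,7S,8R)-germacra-1(10)E,4E,11-triene-6,8-diyl diacetate | CC(=O)O[C@@H]1/C=C(\C)CC/C=C(\C)C[C@@H](OC(C)=O)[C@@H]1C(C)=C | intermediate
15 | (6R,7S,8R)-germacra-1(10)E,4E-diene-6,8-diyl diacetate | CC(=O)O[C@@H]1/C=C(\C)CC/C=C(\C)C[C@@H](OC(C)=O)[C@@H]1C(C)C | intermediate
16 | C1 allylic seleninic acid (C10=C14 exocyclic methylene; C1 not assigned) | CC(=O)O[C@@H]1/C=C(\C)CCC([Se](=O)O)C(=C)C[C@@H](OC(C)=O)[C@@H]1C(C)C | intermediate
17 | (6R,7S,8R)-14-hydroxygermacra-1(10),4E-diene-6,8-diyl diacetate (C2/C9 cis) | CC(=O)O[C@@H]1/C=C(\C)CC/C=C(/CO)C[C@@H](OC(C)=O)[C@@H]1C(C)C | intermediate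
18 | (1R,6R,7S,8R,10R)-1,10-epoxy-14-hydroxygermacr-4E-ene-6,8-diyl diacetate | CC(=O)O[C@@H]1/C=C(\C)CC[C@H]2O[C@@]2(CO)C[C@@H](OC(C)=O)[C@@H]1C(C)C | intermediate
19 | (1R,6R,7S,8R,10S)-1,10-epoxy-14-oxogermacr-4E-ene-6,8-diyl diacetate | CC(=O)O[C@@H]1/C=C(\C)CC[C@H]2O[C@@]2(C=O)C[C@@H](OC(C)=O)[C@@H]1C(C)C | target

## Step count and least certain steps

Total step count: 13. Longest linear sequence: 13 steps (from 1; 6 is bought and enters in step 4).

Step 7 (key step). Lithiation may occur at C12 instead of C6, because an allyl anion with a less substituted far terminus is electronically easier to form. It would be followed by 1,4-elimination of the C8 oxygen substituent or by rearrangement onto C4. Some [1,2] migration may also occur if the temperature rises before the shift is complete. The fallback sets out from 8 and returns at 13; it makes the same C6–C7 bond without the ether bridge and sets C6 separately. The less hindered C6 carbinol of 8 is oxidised with MnO2 to the hydroxy enal F1, and MsCl/LiCl/collidine converts the C12 hydroxyl to give the chloro enal F2. CrCl2 under high dilution (Nozaki–Hiyama allylation) closes the ring to the homoallylic alcohol F3, whose C6 configuration is not relied on. Dess–Martin oxidation gives the enone F4, and Zn/AcOH frees the β-hydroxy enone F5. Hydroxyl-directed 1,3-anti reduction with Me4NBH(OAc)3 then sets C6 from C8 and gives 13.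

Step 6. A second sulfonylation may occur before ring closure, and intermolecular etherification may compete, because closure of a thirteen-membered ring is slow. The fallback sets out from 7 and returns at 10; it differentiates the two ends by their ester types. K2CO3 in EtOH removes only the acetate and gives the hydroxy enoate F6. MsCl/LiCl/collidine gives the C6 allylic chloride F7, and DIBAL-H at −78 °C reduces the enoate to the chloro alcohol F8. NaH under dilution closes F8 to 10.

Step 8. Acid-promoted transannular cyclisation of the 1(10),4-diene or ionisation of the allylic C6 alcohol may occur during the N–O cleavage. The fallback sets out from 10 and returns at 13; it exchanges the protecting group before the sensitive ring exists. Zn/AcOH on 10 gives the hydroxy ether F9, and TBSOTf/2,6-lutidine gives the silyl ether F10. The ring contraction with n-BuLi gives the silyl-protected cyclodecadienol F11, and TBAF gives 13 under non-acidic conditions.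

Step 11. A competing ene reaction at C3/C15 of the other alkene or at C9/C2, over-oxidation to the aldehyde level and incomplete turnover of the alkene geometry may all occur, since the selectivity rests on modest electronic and conformational differences. The fallback sets out from 15 and returns at 17; it brings oxygen in at C1 and then transposes it. One equivalent of buffered mCPBA epoxidises the electron-richer C1=C10 alkene to the 1,10-epoxide F12. Diethylaluminium 2,2,6,6-tetramethylpiperidide in slight excess at 0 °C, where the hindered secondary acetates should survive, isomerises F12 to the exo-methylene C1 allylic alcohol F13. A catalytic perrhenate ester (Ph3SiOReO3) then effects the 1,3-transposition towards the primary alcohol and the more substituted alkene, and should give the less strained ring-cis isomer 17.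

Step 12. Facial selectivity may be poor if the tartrate and the ring conformation are mismatched, and Lewis-acid opening of the new epoxide with participation of C4=C5 may occur. The fallback sets out from 17 and returns at 19; it reverses the polarity of the epoxidation. MnO2 oxidises 17 to the enal F14. A nucleophilic (Weitz–Scheffer type) epoxidation with H2O2 under chiral primary-amine iminium catalysis, which touches only the electron-poor alkene, gives 19 directly.

## Further compounds

F1 | step 7 | (2E,6E,9R,10Z)-12-hydroxy-3,7,11-trimethyl-9-[(2,2,6,6-tetramethylpiperidin-1-yl)oxy]dodeca-2,6,10-trienal | O=C/C=C(\C)CC/C=C(\C)C[C@@H](ON1C(C)(C)CCCC1(C)C)/C=C(/C)CO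
F2 | step 7 | (2E,6E,9R,10Z)-12-chloro-3,7,11-trimethyl-9-[(2,2,6,6-tetramethylpiperidin-1-yl)oxy]dodeca-2,6,10-trienal | O=C/C=C(\C)CC/C=C(\C)C[C@@H](ON1C(C)(C)CCCC1(C)C)/C=C(/C)CCl
F3 | step 7 | 3,7-dimethyl-10-(prop-1-en-2-yl)-9-[(2,2,6,6-tetramethylpiperidin-1-yl)oxy]cyclodeca-2,6-dien-1-ol, C6 (ring C1) not assigned | OC1/C=C(\C)CC/C=C(\C)C[C@@H](ON2C(C)(C)CCCC2(C)C)[C@@H]1C(C)=C
F4 | step 7 | corresponding cyclodeca-2,6-dien-1-one (C6 ketone, O8 still protected) | O=C1/C=C(\C)CC/C=C(\C)C[C@@H](ON2C(C)(C)CCCC2(C)C)[C@@H]1C(C)=C
F5 | step 7 | 9-hydroxy-3,7-dimethyl-10-(prop-1-en-2-yl)cyclodeca-2,6-dien-1-one (C6 ketone, free C8 hydroxyl) | O=C1/C=C(\C)CC/C=C(\C)C[C@@H](O)[C@@H]1C(C)=C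
F6 | step 6 | ethyl (2Z,4R,6E,10E)-12-hydroxy-2,6,10-trimethyl-4-[(2,2,6,6-tetramethylpiperidin-1-yl)oxy]dodeca-2,6,10-trienoate | OC/C=C(\C)CC/C=C(\C)C[C@@H](ON1C(C)(C)CCCC1(C)C)/C=C(/C)C(=O)OCC
F7 | step 6 | ethyl (2Z,4R,6E,10E)-12-chloro-2,6,10-trimethyl-4-[(2,2,6,6-tetramethylpiperidin-1-yl)oxy]dodeca-2,6,10-trienoate | ClC/C=C(\C)CC/C=C(\C)C[C@@H](ON1C(C)(C)CCCC1(C)C)/C=C(/C)C(=O)OCC
F8 | step 6 | (2Z,4R,6E,10E)-12-chloro-2,6,10-trimethyl-4-[(2,2,6,6-tetramethylpiperidin-1-yl)oxy]dodeca-2,6,10-trien-1-ol | ClC/C=C(\C)CC/C=C(\C)C[C@@H](ON1C(C)(C)CCCC1(C)C)/C=C(/C)CO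
F9 | step 8 | (3E,7E,10R,11Z)-4,8,12-trimethyl-1-oxacyclotrideca-3,7,11-trien-10-ol | O1C/C=C(\C)CC/C=C(\C)C[C@@H](O)/C=C(/C)C1
F10 | step 8 | tert-butyldimethylsilyl ether of F9 | O1C/C=C(\C)CC/C=C(\C)C[C@@H](O[Si](C)(C)C(C)(C)C)/C=C(/C)C1
F11 | step 8 | 9-(tert-butyldimethylsilyloxy)-3,7-dimethyl-10-(prop-1-en-2-yl)cyclodeca-2,6-dien-1-ol, configuration as in 12 | O[C@@H]1/C=C(\C)CC/C=C(\C)C[C@@H](O[Si](C)(C)C(C)(C)C)[C@@H]1C(C)=C
F12 | step 11 | (6R,7S,8R)-1,10-epoxygermacr-4E-ene-6,8-diyl diacetate, trans-epoxide, face not assigned | CC(=O)O[C@@H]1/C=C(\C)CCC2OC2(C)C[C@@H](OC(C)=O)[C@@H]1C(C)C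
F13 | step 11 | (6R,7S,8R)-1-hydroxygermacra-4E,10(14)-diene-6,8-diyl diacetate, C1 not assigned | CC(=O)O[C@@H]1/C=C(\C)CCC(O)C(=C)C[C@@H](OC(C)=O)[C@@H]1C(C)C
F14 | step 12 | (6R,7S,8R)-14-oxogermacra-1(10),4E-diene-6,8-diyl diacetate, C2 and C9 cis | CC(=O)O[C@@H]1/C=C(\C)CC/C=C(/C=O)C[C@@H](OC(C)=O)[C@@H]1C(C)C
A1 | alternative 1 | open-chain (E)-vinyl iodide (C5) aldehyde (C6) with C8 silyl ether and C7 isopropyl | I/C=C(\C)CC/C=C(\C)C[C@@H](O[Si](C)(C)C(C)(C)C)[C@@H](C=O)C(C)C
A2 | alternative 1 | 8-silyloxygermacra-1(10)E,4E-dien-6-ol, C6 not assigned | OC1/C=C(\C)CC/C=C(\C)C[C@@H](O[Si](C)(C)C(C)(C)C)[C@@H]1C(C)C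
A3 | alternative 2 | cis-1-vinyl-2-isopropenyl-4-isopropyl-3,5-bis(silyloxy)cyclohexan-1-ol (ring C10, C5, C6, C7, C8, C9) | C=C[C@@]1(O)C[C@@H](O[Si](C)(C)C(C)(C)C)[C@H](C(C)C)[C@H](O[Si](C)(C)C(C)(C)C)[C@H]1C(C)=C
A4 | alternative 2 | 6,8-bis(silyloxy)-14-norgermacr-4E-en-10-one | CC(C)(C)[Si](C)(C)O[C@@H]1/C=C(\C)CCCC(=O)C[C@@H](O[Si](C)(C)C(C)(C)C)[C@@H]1C(C)C
A5 | alternative 3 | open-chain C1 aldehyde with a C10 phosphonoacetate terminus | O=CCC/C(C)=C/[C@@H](O[Si](C)(C)C(C)(C)C)[C@@H](C(C)C)[C@H](O[Si](C)(C)C(C)(C)C)CC(C(=O)OCC)P(=O)(OCC)OCC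
A6 | alternative 3 | ethyl 6,8-bis(silyloxy)germacra-1(10),4E-dien-14-oate, C2 and C9 cis | CCOC(=O)/C1=C/CC/C(C)=C/[C@@H](O[Si](C)(C)C(C)(C)C)[C@@H](C(C)C)[C@H](O[Si](C)(C)C(C)(C)C)C1
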